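The data come from a simulation from invented constants, and the scatter is random.

In a one-step world each L leaving the solid would become Z with one fixed chance, and percent Z would be that chance times percent dissolved. So we follow one molecule through the dawn run.

- dawn: L 1.1 M; D 1.1 equiv; run made earlier
- flask: L 0.54 M; D 1.10 equiv; time 8.0 min

dawn run (percent of the L charged)

| time / s | Z / % | L / % |
|---|---|---|
| 10.0 | 4.4 | 71.7 |
| 20.0 | 6.8 | 50.4 |
| 30.0 | 8.5 | 30.7 |
| 40.0 | 9.0 | 17.1 |
| 50.0 | 9.7 | 4.8 |

(each reading ± 0.5 percentage points)

- L is a solid; its amount is given per volume of the solution
- the analysis behind the earlier runs scatters by 0.5 percentage points, standard deviation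
- candidate steps: G + D -> E + Q; G + D -> Z + Q; D + Z -> J + Q; L <-> G; D + E -> J + Q
- at the start none of L is in solution

* time up to 8.0 min at which Z stands highest
* the amount of Z, in percent of the L charged, at that time

At the first dawn reading, Z divided by the L that has left the solid is 15.5 %. That ratio is the early Z share, an apparent selectivity, and it carries the scatter of the readings. The bench rule multiplies it by the whole charge.

The rule meets its border at the last dawn reading, where the same ratio is 10.2 %. That keeps 0.655 of the early share, so a third has been lost. We read this as a further fork, Z meeting D to give J.

In the new flask D starts at 0.491 of its dawn concentration, which is half. If L dissolves at the dawn molar rate, it also finishes in about half the time, so we shrink the loss to a quarter. Our reckoning is then 14.3 %.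

The forecast gives 13.5 % at 0.55 min: “Z should therefore peak near 13–14%, just after the solid disappears”. Its amount lies slightly below ours.

The flask gives 16.4 % at 0.596 min, more than our reckoning. That is 1.06 times the early share, but the share was read early in the dawn run and this is a later moment in another flask, so their closeness is no check. At that time this flask also holds G at 38.7 % and J at 24.8 %.

    G + D → E + Q (k = 0.0520 M⁻¹ s⁻¹)
    G + D → Z + Q (k = 0.0890 M⁻¹ s⁻¹)
    D + Z → J + Q (k = 0.210 M⁻¹ s⁻¹)
    L ⇌ G, rate k4*(cs4 - [G]) while solid is left; crystals form when [G] > cs4 (solubility = 0.450 M, k = 0.0870 s⁻¹)
    D + E → J + Q (k = 0.0240 M⁻¹ s⁻¹)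

For the neighbour flask, like this one but with 0.660 equiv of D, the plain early share gives an estimate of 15.5 % of the L charged. The computed neighbour flask reaches 17.1 %.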